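(Readings and results were computed for an exercise.)

In a one-step world each Z charged would become G and stay there, so the flask could wait for its full time. The earlier runs showed otherwise.

| setting | south-west | south-east | flask |
|---|---|---|---|
| Z | 0.20 M | 0.29 M | 0.39 M |
| remark | run made earlier | run made earlier |  |
| time |  |  | 12 d |

| run | time / d | G / % | Z / % |
|---|---|---|---|
| south-west | 0.125 | 78.6 | 13.4 |
| south-west | 0.417 | 71.4 | 2.9 |
| south-west | 1.25 | 36.9 | 0.8 |
| south-west | 5.00 | 2.8 | 0.5 |
| south-west | 15.0 | 0.9 | 0 |
| south-east | 0.125 | 73.0 | 14.6 |
| south-east | 0.417 | 71.9 | 1.8 |
| south-east | 1.25 | 37.2 | 2.7 |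
| south-east | 5.00 | 2.9 | 0 |
| south-east | 15.0 | 0.5 | 0 |

(scatter of a reading: 1 percentage point)

- the moment within 12 d at which there is most G
- the amount of G, in percent of the Z charged, at that time
- the first time at which G reaches 41%, in the same percent

- a reading or a percentage of G counts all its forms, free or not

I wrote the balance of G: it gained what Z gave and lost in proportion to what stood, so it stood highest where gain and loss met. In the south-west run Z was down to 13.4% at 0.125 d, which, read as first order, gave Z a half-life of 0.0431 d. G then fell from 71.4% to 36.9% between 0.417 d and 1.25 d, so it halved in 0.875 d. I called this the fading half-life of G, a reading that carries the scatter. The south-east run, over the same stretch, gave 0.876 d. Because the half-life of G's fading was far longer than the half-life of Z, I expected an early peak and then a long decline, with the fading of G as the rate-limiting step of that decline. I carried the same half-life to 0.39 M, which lay beyond the charges tried.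

The forecast for that flask put most G at 0.21 d, with 83% there, and the asked level at 0.9 h. Of that last figure it said: “No early points constrain this, so any induction would shift it.”

The flask gave 81.2% at 0.222 d, and it reached the asked level at 1.18 h, later than the forecast.

    G → L (k = 1.00 × 10⁻⁵ /s)
    2 Z ⇌ D (K = 3.70 /M, k = 0.00710 /M/s)
    J ⇌ G, rate k3*(cs3 - [G]) while solid is left; crystals form when [G] > cs3 (solubility = 0.390 M, k = 8.30 × 10⁻⁴ /s)
    Z ⇌ G (K = 26.0, k = 2.70 × 10⁻⁴ /s)

At the start in this flask, the forward rate at which Z was used in turning into G was 0.049 of the forward rate at which Z was used in turning into D. From its peak, the fading half-life put G at 37.4% by 1.20 d, and the flask held 37.9%. The neighbour flask charged with 1.6 M of Z reached 88.6% and held 0.0222% of G at 12.0 d. At the same half-life that drop takes 10.5 d, less than the 12 d that the neighbour flask ran.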